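Atom labels used throughout: chroman O1, C2, C3, C4, C4a–C8a (ring A is the benzo ring, ring C the pyran ring); ring B is the pendant six-membered ring, C1'–C6', bound to C3 through C1'.

## The problem

Abruquinone B (13) is an isoflavan quinone: a 6,7,8-trimethoxychroman (rings A and C) that carries a 2,3-dimethoxy-1,4-benzoquinone (ring B) at C3. Its only stereocentre is C3 (S), a CH flanked by the methylene groups C2 and C4 and by ring B; since no second stereocentre exists to relay from, C3 has to be set by a catalyst or reagent on a prochiral precursor. A synthesis has to join ring B to C3, close ring C and fix C3, ideally in one operation. The quinone tolerates neither nucleophiles, bases, hydride nor hydrogenation, and once it is present C3–H can be lost by tautomerisation, so ring B should travel as a protected phenol and be oxidised last. Ring A is a tetra-oxygenated arene with a para oxygen pair (O1 and the 6-methoxy group), which rules out an unselective oxidative demethylation at the end. Any intermediate with C2 at the carbonyl level makes C3 both α-carbonyl and benzylic, hence epimerisable. The enabling feature is that ring A with O1 is 2,3,4-trimethoxyphenol (8), whose only unsubstituted carbon next to the hydroxyl is the future C4a, while C4–C3–C2 with ring B on C3 is a 2-arylacrolein when C2 is drawn as an aldehyde. The phenol carbon can then bond to the CH2 terminus (C4–C4a), the phenol oxygen to the carbonyl carbon (O1–C2), and a proton to C3.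

## Retrosynthesis

**13 to 12 and 11.** The two quinone carbonyls (C2' and C5') are traced back to phenol 12, with the hydroxyl on C2' and hydrogen on C5'. A radical oxidant that acts only on free phenols reaches the para-quinone on ring B and leaves the fully etherified ring A alone. A hydroquinone dimethyl ether on ring B was rejected, because its oxidative demethylation would also attack the para oxygen pair of ring A. The phenol is masked as benzyl ether 11, which survives ylide, acid and Lewis acid chemistry and leaves by hydrogenolysis; the chroman has no benzylic C–O bond to lose.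

**11 to 10.** The C2–H bond is replaced by C2–OH. This adds one oxygen but turns the chroman into a chroman-2-ol, the retron of a phenol–enal annulation. The forward step must remove the anomeric hydroxyl without base, because C3 in 10 is α to a masked aldehyde.

**10 to 7 and 8 (by way of 9).** The bonds C4–C4a and O1–C2 are cut and the hydrogen on C3 is removed, giving the achiral 2-arylacrolein 7 and phenol 8; the open hydroxy aldehyde 9 lies between them and 10. Cutting only O1–C2 or O1–C8a would leave a 1,3-diaryl-2-propyl unit whose stereocentre has to be made earlier, in a longer linear sequence under auxiliary control. Cutting C3–C1' would require an enantioselective arylation of a preformed chroman. The chosen cut divides the target into two stereocentre-free halves of similar size and makes the ring, two skeletal bonds and C3 at once. It asks for C-alkylation at the one free ortho carbon of 8, enantioselective protonation of the enamine that results, and a lactol that is reduced before it can epimerise.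

**7 to 6.** The C3=C4 double bond is cut; C4 comes from a one-carbon electrophile in a Mannich condensation–elimination on arylacetaldehyde 6. A cross-coupling route to 7 would need an aryl halide or boronate of ring B that is not at hand, whereas 6 derives from a cheap salicylaldehyde.

**6 to 5, 2 and 1 (with 3 and 4).** Aldehyde 6 is the hydrolysis product of enol ether 5, whose C2=C3 double bond comes from a Wittig reaction of benzaldehyde 2 with ylide 4, generated from phosphonium salt 3. Aldehyde 2 is the benzyl ether of commercial 1. The aldehyde carbon of 1 becomes C3, the ylide carbon C2.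

## Roads not taken

**Alternative 1:** pterocarpan detour by chromene–quinone [3+2] annulation.
- Cut: C3–C1', with a temporary bond from a ring B oxygen to C4.
- Forward key step: 6,7,8-trimethoxy-2H-chromene A1 and 2,3-dimethoxy-1,4-benzoquinone A2 are joined by a chiral tetravalent titanium TADDOLate made from TiCl2(OiPr)2. Quinone A2 is held through a carbonyl oxygen and the neighbouring methoxy oxygen, C3 of A1 attacks the quinone CH carbon, and the adjacent quinone oxygen captures the benzylic cation at C4. The product is the cis-pterocarpan A3. Hydrogenolysis of the benzylic C4–O bond would give hydroquinone A4, and a mild oxidant 13.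
- Merits: ring B arrives at the right oxidation level with no protecting group. A1 is two steps from 8 (propargylation, Claisen cyclisation). The whole route is about six steps. The bond construction is an established way to pterocarpans.
- Weak points: the enantioselective version of this reaction class relies on stoichiometric or larger amounts of the chiral titanium complex. Facial control rests on a single chelate and is sensitive to the alkene. Cyclobutane formation and cationic rearrangements compete. A1 is acid-labile and electron-rich, so oligomerisation and electron transfer from A1 to A2 are to be expected under a strong Lewis acid. Two stereocentres are made and one is then destroyed.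
- Comparison: this road is shorter and its bond-forming event is closer to precedent than step 5. The chosen plan sets against it a substoichiometric organic catalyst, two partners that are neither oxidants nor acid-labile, and a stereocentre set by proton transfer inside a covalently bound catalyst–substrate intermediate. The price is two more steps and one protecting group.

**Alternative 2:** electrochemical nickel-catalysed decarboxylative closure of C4–C4a.
- Cut: C4–C4a only. O1–C2 and the stereocentre are already present in the N-hydroxyphthalimide ester A5, which carries the activated carboxyl on C4 and bromine on C4a.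
- Forward key step: cathodic reduction with NiBr2·glyme and 4,4'-di-tert-butyl-2,2'-bipyridine fragments the ester to CO2 and a primary C4 radical. The radical is captured by the arylnickel species formed at the C4a–Br bond, and reductive elimination closes ring C to chroman A6.
- Merits: after C3 is set it is never next to a carbonyl group or a cation, so it is configurationally safer than in the chosen plan, where lactol 10 is epimerisable. The closure is intramolecular, six-membered and mild.
- Weak points: the key step creates no stereocentre, so C3 needs a separate asymmetric step beforehand, for example a rhodium-catalysed conjugate arylation of a 4-aryloxycrotonate with an ortho-alkoxy arylboronic acid, which is prone to protodeboronation. The aryl bromide sits on a very electron-rich ring next to the ether oxygen, a slow case for oxidative addition to low-valent nickel. The primary radical lies next to the aryl-bearing carbon and can undergo a 1,2-aryl shift or hydrogen abstraction if capture is slow. The sequence is linear and at least as long as the chosen one.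
- Comparison: better configurational security, no gain in length, and the stereochemical problem is only moved to an earlier step. The chosen plan sets convergence against it: ring, two bonds and C3 from two simple achiral pieces in one step.

**Alternative 3:** three-component conjunctive coupling on a vinylboron ate complex.
- Cut: C3–C1' and C4–C4a; C2 is not yet present.
- Forward key step: [3,4-dimethoxy-2-(methoxymethoxy)phenyl]lithium A7 adds to vinylboronic acid pinacol ester A8 to give an ate complex. Pd(OAc)2 with a chiral MandyPhos ligand and 1-(benzyloxy)-6-bromo-2,3,4-trimethoxybenzene A9 then trigger a 1,2-shift of the ring B aryl from boron to C3 while arylpalladium bonds C4. The product is the secondary boronate A10. Matteson homologation and oxidation would supply C2–OH, hydrogenolysis the ring A phenol, a Mitsunobu reaction the O1–C2 bond, and acetal cleavage and oxidation 13.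
- Merits: two skeletal bonds and C3 are made in one ligand-controlled catalytic step on the best-established substrate class for this reaction. The stereocentre is a configurationally stable C–B bond and every later step is stereospecific. In reliability of the stereochemical course this road is ahead of the chosen plan.
- Weak points: both aryl partners carry an ortho alkoxy group, so the aryl group that migrates in the ate complex of A7 and A8 is hindered, and the electrophile A9 is hindered and electron-rich. Bromide released from A9 inhibits the coupling unless it is scavenged or a triflate is used. Ring C is not closed and C2 is missing, so about five operations stand between A10 and the final oxidation, roughly ten in all, with two orthogonal phenol protecting groups.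
- Comparison: safer stereochemistry, lower step economy. The chosen plan closes the ring in the same step that sets C3 and needs one protecting group.

Key step: step 5

Assumption: the facial sense of the protonation in step 5 cannot be derived with certainty for this substrate pair; the route is written for that enantiomer of the catalyst, N1,N1-diethyl-3,3-dimethylbutane-1,2-diamine as its TfOH salt (from L- or D-tert-leucine), which gives the (3S)-lactol.

## Route

Step 1
Reactants: 1 2-hydroxy-3,4-dimethoxybenzaldehyde
Product: 2 2-(benzyloxy)-3,4-dimethoxybenzaldehyde
Conditions: BnBr, K2CO3, DMF, 60 °C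
Reagents that add atoms: benzyl bromide, BrCc1ccccc1
Why: Williamson etherification of the phenoxide; the hydrogen bond to the ortho-formyl group slows but does not prevent alkylation in warm DMF, and the benzyl ether withstands ylide, aqueous acid, amine catalysis and BF3 at low temperature yet leaves by hydrogenolysis.

Step 2
Reactants: 2 2-(benzyloxy)-3,4-dimethoxybenzaldehyde; 3 (methoxymethyl)triphenylphosphonium chloride
Product: 5 2-(benzyloxy)-3,4-dimethoxy-1-(2-methoxyethenyl)benzene (E/Z mixture), via (methoxymethylidene)triphenylphosphorane 4 (not isolated)
Conditions: 3, KOtBu, THF, 0 °C; then 2, 0 °C to rt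
Reagents that add atoms: none
Why: Wittig methoxymethylenation of a non-enolisable aldehyde by the non-stabilised ylide 4; the E/Z ratio is irrelevant because both isomers hydrolyse to the same aldehyde.

Step 3
Reactants: 5 2-(benzyloxy)-3,4-dimethoxy-1-(2-methoxyethenyl)benzene
Product: 6 2-[2-(benzyloxy)-3,4-dimethoxyphenyl]acetaldehyde
Conditions: 2 M aq. HCl, THF, 50 °C
Reagents that add atoms: water, O
Why: Acid-catalysed enol ether hydrolysis (C-protonation, capture of the oxocarbenium ion by water, loss of methanol); the benzyl ether is inert to dilute acid, and the enolisable aldehyde 6 is used at once to limit self-condensation.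

Step 4
Reactants: 6 2-[2-(benzyloxy)-3,4-dimethoxyphenyl]acetaldehyde
Product: 7 2-[2-(benzyloxy)-3,4-dimethoxyphenyl]prop-2-enal
Conditions: 37% aq. CH2O, pyrrolidine (10 mol%), EtCO2H (10 mol%), i-PrOH, 45 °C
Reagents that add atoms: formaldehyde, C=O
Why: Amine-catalysed α-methylenation (Mannich condensation of the enamine of 6 with the formaldehyde-derived iminium ion, then β-elimination of the amine); the product is kept cold and in solution because 2-arylacroleins dimerise by hetero-Diels–Alder reaction when concentrated.

Step 5
Reactants: 7 2-[2-(benzyloxy)-3,4-dimethoxyphenyl]prop-2-enal; 8 2,3,4-trimethoxyphenol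
Product: 10 (3S)-3-[2-(benzyloxy)-3,4-dimethoxyphenyl]-6,7,8-trimethoxy-3,4-dihydro-2H-chromen-2-ol (mixture of C2 anomers), via ring-opened (2S)-hydroxy aldehyde 9 (not isolated)
Conditions: 8 (1.5 equiv), t-BuCH(NH2)CH2NEt2·TfOH (20 mol%, the enantiomer that furnishes the drawn configuration), CHCl3, 0 °C
Reagents that add atoms: none
Why: Proposed new method: the primary amino group of the catalyst condenses with the α-branched enal 7 to an iminium ion (secondary amines do this poorly with α-substituted acroleins), and phenol 8, held by a hydrogen bond from its hydroxyl to the ammonium triflate ion pair, attacks the unhindered CH2 terminus through its only free ortho carbon in a Friedel–Crafts conjugate addition (C4–C4a). Rearomatisation leaves a planar enamine whose α-carbon (C3) is protonated by the neighbouring tertiary ammonium N–H of the catalyst, and hydrolysis of the resulting iminium ion releases hydroxy aldehyde 9 and the free amine. Ring C then closes by 6-exo-trig addition of the phenol oxygen to the aldehyde carbon (O1–C2) to give lactol 10. The closest known reaction types are the primary–tertiary diamine/TfOH-catalysed Friedel–Crafts addition of indoles to α-substituted acroleins with enantioselective enamine protonation and the amine-catalysed Friedel–Crafts/hemiacetalisation of phenols and naphthols with enals to chroman-2-ols; their union on an α-aryl acrolein and a simple polymethoxyphenol is the new element. C3 is set by the catalyst, which hands the proton to one face of the non-stereogenic enamine carbon inside the chiral ion pair, while the anomeric carbon C2 forms as an equilibrating mixture that is erased in step 6. The step needs C- over O-alkylation, which follows because the oxa-Michael adduct can revert whereas C–C bond formation is sealed by rearomatisation and lactol closure, and it needs attack at C6 of 8 and not at C5, which the substrate secures because C6 is the only unsubstituted carbon ortho to the hydroxyl, the strongest donor and the group bound to the catalyst, and is also para to the 3-methoxy group. Lactol closure also withdraws the α-aryl aldehyde from the amine and so limits enamine-mediated racemisation of C3, and the excess of 8 suppresses a second alkylation of the product at C5.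

Step 6
Reactants: 10 (3S)-3-[2-(benzyloxy)-3,4-dimethoxyphenyl]-6,7,8-trimethoxy-3,4-dihydro-2H-chromen-2-ol
Product: 11 (3S)-3-[2-(benzyloxy)-3,4-dimethoxyphenyl]-6,7,8-trimethoxy-3,4-dihydro-2H-chromene
Conditions: Et3SiH, BF3·OEt2, CH2Cl2, −78 °C
Reagents that add atoms: none
Why: Ionic hydrogenation of a lactol: BF3 ionises the anomeric hydroxyl to the O-aryl oxocarbenium ion, which takes hydride from Et3SiH; with no base present and at low temperature C3 next to the cation is not deprotonated, so its configuration is retained, and the benzyl ether is untouched.

Step 7
Reactants: 11 (3S)-3-[2-(benzyloxy)-3,4-dimethoxyphenyl]-6,7,8-trimethoxy-3,4-dihydro-2H-chromene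
Product: 12 2,3-dimethoxy-6-[(3S)-6,7,8-trimethoxy-3,4-dihydro-2H-chromen-3-yl]phenol
Conditions: H2 (1 atm), Pd/C, EtOAc, rt
Reagents that add atoms: none
Why: Heterogeneous hydrogenolysis of the benzylic C–O bond of the aryl benzyl ether; the chroman has no benzylic C–O bond, the methyl ethers are inert and C3 is not involved.

Step 8
Reactants: 12 2,3-dimethoxy-6-[(3S)-6,7,8-trimethoxy-3,4-dihydro-2H-chromen-3-yl]phenol
Product: 13 abruquinone B, 2,3-dimethoxy-5-[(3S)-6,7,8-trimethoxy-3,4-dihydro-2H-chromen-3-yl]cyclohexa-2,5-diene-1,4-dione
Conditions: (KSO3)2NO, KH2PO4, H2O/acetone, rt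
Reagents that add atoms: potassium nitrosodisulfonate (Fremy's salt), [K+].[K+].[O]N(S(=O)(=O)[O-])S(=O)(=O)[O-]
Why: Teuber oxidation: two equivalents of the nitrosodisulfonate radical turn a phenol with a free para position (C5') into the para-quinone by hydrogen abstraction, radical coupling at C5' and loss of imidodisulfonate; only ring B has a free hydroxyl, so ring A is spared, and the buffered neutral medium avoids tautomerisation of the quinone towards C3.

## Compound list

1 | 2-hydroxy-3,4-dimethoxybenzaldehyde | COc1ccc(C=O)c(O)c1OC | starting material
2 | 2-(benzyloxy)-3,4-dimethoxybenzaldehyde | COc1ccc(C=O)c(OCc2ccccc2)c1OC | intermediate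
3 | (methoxymethyl)triphenylphosphonium chloride | COC[P+](c1ccccc1)(c1ccccc1)c1ccccc1.[Cl-] | starting material
4 | (methoxymethylidene)triphenylphosphorane | COC=P(c1ccccc1)(c1ccccc1)c1ccccc1 | intermediate (not isolated)
5 | 2-(benzyloxy)-3,4-dimethoxy-1-(2-methoxyethenyl)benzene (E/Z mixture) | COC=Cc1ccc(OC)c(OC)c1OCc1ccccc1 | intermediate
6 | 2-[2-(benzyloxy)-3,4-dimethoxyphenyl]acetaldehyde | COc1ccc(CC=O)c(OCc2ccccc2)c1OC | intermediate
7 | 2-[2-(benzyloxy)-3,4-dimethoxyphenyl]prop-2-enal | C=C(C=O)c1ccc(OC)c(OC)c1OCc1ccccc1 | intermediate
8 | 2,3,4-trimethoxyphenol | COc1ccc(O)c(OC)c1OC | starting material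
9 | (2S)-2-[2-(benzyloxy)-3,4-dimethoxyphenyl]-3-(2-hydroxy-3,4,5-trimethoxyphenyl)propanal | COc1ccc([C@@H](C=O)Cc2cc(OC)c(OC)c(OC)c2O)c(OCc2ccccc2)c1OC | intermediate (not isolated)
10 | (3S)-3-[2-(benzyloxy)-3,4-dimethoxyphenyl]-6,7,8-trimethoxy-3,4-dihydro-2H-chromen-2-ol (mixture of C2 anomers) | COc1ccc([C@H]2C(O)Oc3c(cc(OC)c(OC)c3OC)C2)c(OCc2ccccc2)c1OC | intermediate
11 | (3S)-3-[2-(benzyloxy)-3,4-dimethoxyphenyl]-6,7,8-trimethoxy-3,4-dihydro-2H-chromene | COc1ccc([C@H]2COc3c(cc(OC)c(OC)c3OC)C2)c(OCc2ccccc2)c1OC | intermediate
12 | 2,3-dimethoxy-6-[(3S)-6,7,8-trimethoxy-3,4-dihydro-2H-chromen-3-yl]phenol | COc1ccc([C@H]2COc3c(cc(OC)c(OC)c3OC)C2)c(O)c1OC | intermediate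
13 | abruquinone B, 2,3-dimethoxy-5-[(3S)-6,7,8-trimethoxy-3,4-dihydro-2H-chromen-3-yl]cyclohexa-2,5-diene-1,4-dione | COC1=C(OC)C(=O)C([C@H]2COc3c(cc(OC)c(OC)c3OC)C2)=CC1=O | target

## Step count and risks

Total step count: 8. Longest linear sequence: 8 steps (1 to 13); phenol 8 enters at step 5.

**Step 5 (key step, proposed new method).** Three processes are most likely to go wrong. The first is loss of enantioselectivity: the enamine can be protonated outside the chiral ion pair by a phenolic hydroxyl, either that of the adduct through a six-membered transition state or that of excess 8, and the open form 9 can also epimerise through its enamine with the catalyst. The second is attack at C5 of 8, or a second alkylation of the product. The third is dimerisation of 7 outrunning the addition.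

Fallback (known chemistry, auxiliary control; sets out from 6 and returns at 11): Pinnick oxidation of 6 (NaClO2, NaH2PO4, 2-methylbut-2-ene) would give 2-[2-(benzyloxy)-3,4-dimethoxyphenyl]acetic acid F1. Its pivalic mixed anhydride is coupled with lithiated (4S)-4-benzyl-1,3-oxazolidin-2-one to (4S)-4-benzyl-3-{[2-(benzyloxy)-3,4-dimethoxyphenyl]acetyl}-1,3-oxazolidin-2-one F2. Purchased (3,4,5-trimethoxyphenyl)methanol F3 is brominated with N-bromosuccinimide to (2-bromo-3,4,5-trimethoxyphenyl)methanol F4 and converted with PBr3 into 2-bromo-1-(bromomethyl)-3,4,5-trimethoxybenzene F5. Evans alkylation of the sodium Z-enolate of F2 (NaHMDS, THF, −78 °C) with F5, on the face opposite the auxiliary benzyl group, gives (4S)-4-benzyl-3-[(2S)-2-[2-(benzyloxy)-3,4-dimethoxyphenyl]-3-(2-bromo-3,4,5-trimethoxyphenyl)propanoyl]-1,3-oxazolidin-2-one F6. LiBH4 removes the auxiliary at once to give (2S)-2-[2-(benzyloxy)-3,4-dimethoxyphenyl]-3-(2-bromo-3,4,5-trimethoxyphenyl)propan-1-ol F7. Intramolecular Buchwald–Hartwig etherification (Pd(OAc)2, 2-(di-tert-butylphosphino)-1,1'-binaphthyl, Cs2CO3, toluene, 80 °C) closes O1–C8a to 11. The stereocentre then comes from the auxiliary, at the cost of seven operations in place of steps 4 to 6.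

**Step 6.** The risk is erosion of configuration at C3: the oxocarbenium ion can lose the benzylic C3 proton to give the conjugated 4H-chromene, which is reprotonated and reduced without control. The cation can also be trapped by an electron-rich arene. Fallback (from 10 to 11): NaBH4 in EtOH at 0 °C reduces the open form to 6-[(2S)-2-[2-(benzyloxy)-3,4-dimethoxyphenyl]-3-hydroxypropyl]-2,3,4-trimethoxyphenol F8. A Mitsunobu reaction (PPh3, DIAD, THF, 0 °C) then closes O1–C2 by displacement at the primary carbon, which does not touch C3, and gives 11.

**Step 4.** The risks are aldol self-condensation of 6 under the amine/acid conditions and oligomerisation of 7 on concentration. Fallback (from 5 to 7, bypassing free 6): a Mannich reaction of enol ether 5 with dimethylmethylideneammonium iodide (Eschenmoser's salt) in CH2Cl2, followed by aqueous work-up, would give 2-[2-(benzyloxy)-3,4-dimethoxyphenyl]-3-(dimethylamino)propanal F9, storable as its hydrochloride. Quaternisation with iodomethane and elimination with NaHCO3 releases 7 in solution directly before step 5.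

**Step 8.** The risks are incomplete oxidation of the hindered phenol and further oxidation of the electron-rich product on long exposure. Fallback (from 12 to 13, classical aminophenol route): azo coupling of the phenoxide of 12 at the free para position with diazotised sulfanilic acid gives sodium 4-[(E)-{4-hydroxy-2,3-dimethoxy-5-[(3S)-6,7,8-trimethoxy-3,4-dihydro-2H-chromen-3-yl]phenyl}diazenyl]benzenesulfonate F10. Na2S2O4 cleaves the azo bond to 4-amino-2,3-dimethoxy-6-[(3S)-6,7,8-trimethoxy-3,4-dihydro-2H-chromen-3-yl]phenol F11. FeCl3 in dilute aqueous acid oxidises the para-aminophenol to the quinone imine, which hydrolyses to 13.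

## Further compounds

F1 | step 5 | 2-[2-(benzyloxy)-3,4-dimethoxyphenyl]acetic acid | COc1ccc(CC(=O)O)c(OCc2ccccc2)c1OC
F2 | step 5 | (4S)-4-benzyl-3-{[2-(benzyloxy)-3,4-dimethoxyphenyl]acetyl}-1,3-oxazolidin-2-one | COc1ccc(CC(=O)N2[C@@H](Cc3ccccc3)COC2=O)c(OCc2ccccc2)c1OC
F3 | step 5 | (3,4,5-trimethoxyphenyl)methanol (purchased) | COc1cc(CO)cc(OC)c1OC
F4 | step 5 | (2-bromo-3,4,5-trimethoxyphenyl)methanol | COc1cc(CO)c(Br)c(OC)c1OC
F5 | step 5 | 2-bromo-1-(bromomethyl)-3,4,5-trimethoxybenzene | COc1cc(CBr)c(Br)c(OC)c1OC
F6 | step 5 | (4S)-4-benzyl-3-[(2S)-2-[2-(benzyloxy)-3,4-dimethoxyphenyl]-3-(2-bromo-3,4,5-trimethoxyphenyl)propanoyl]-1,3-oxazolidin-2-one | O=C([C@@H](Cc1cc(OC)c(OC)c(OC)c1Br)c1ccc(OC)c(OC)c1OCc1ccccc1)N1[C@@H](Cc2ccccc2)COC1=O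
F7 | step 5 | (2S)-2-[2-(benzyloxy)-3,4-dimethoxyphenyl]-3-(2-bromo-3,4,5-trimethoxyphenyl)propan-1-ol | OC[C@@H](Cc1cc(OC)c(OC)c(OC)c1Br)c1ccc(OC)c(OC)c1OCc1ccccc1
F8 | step 6 | 6-[(2S)-2-[2-(benzyloxy)-3,4-dimethoxyphenyl]-3-hydroxypropyl]-2,3,4-trimethoxyphenol | COc1ccc([C@@H](CO)Cc2cc(OC)c(OC)c(OC)c2O)c(OCc2ccccc2)c1OC
F9 | step 4 | 2-[2-(benzyloxy)-3,4-dimethoxyphenyl]-3-(dimethylamino)propanal (racemic) | COc1ccc(C(CN(C)C)C=O)c(OCc2ccccc2)c1OC
F10 | step 8 | sodium 4-[(E)-{4-hydroxy-2,3-dimethoxy-5-[(3S)-6,7,8-trimethoxy-3,4-dihydro-2H-chromen-3-yl]phenyl}diazenyl]benzenesulfonate | COc1c(/N=N/c2ccc(S(=O)(=O)[O-])cc2)cc([C@H]2COc3c(cc(OC)c(OC)c3OC)C2)c(O)c1OC.[Na+]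
F11 | step 8 | 4-amino-2,3-dimethoxy-6-[(3S)-6,7,8-trimethoxy-3,4-dihydro-2H-chromen-3-yl]phenol | COc1c(N)cc([C@H]2COc3c(cc(OC)c(OC)c3OC)C2)c(O)c1OC
A1 | alternative 1 | 6,7,8-trimethoxy-2H-chromene | COc1cc2C=CCOc2c(OC)c1OC
A2 | alternative 1 | 2,3-dimethoxy-1,4-benzoquinone | COC1=C(OC)C(=O)C=CC1=O
A3 | alternative 1 | (6aS,11aS)-8-hydroxy-2,3,4,9,10-pentamethoxypterocarpan (cis) | Oc1cc2c(c(OC)c1OC)O[C@@H]1c3cc(OC)c(OC)c(OC)c3OC[C@H]21
A4 | alternative 1 | 2,3-dimethoxy-5-[(3S)-6,7,8-trimethoxy-3,4-dihydro-2H-chromen-3-yl]benzene-1,4-diol | COc1c(O)cc([C@H]2COc3c(cc(OC)c(OC)c3OC)C2)c(O)c1OC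
A5 | alternative 2 | 1,3-dioxoisoindolin-2-yl (3S)-4-(6-bromo-2,3,4-trimethoxyphenoxy)-3-[3,4-dimethoxy-2-(methoxymethoxy)phenyl]butanoate | COCOc1c([C@@H](COc2c(Br)cc(OC)c(OC)c2OC)CC(=O)ON2C(=O)c3ccccc3C2=O)ccc(OC)c1OC
A6 | alternative 2 | (3S)-3-[3,4-dimethoxy-2-(methoxymethoxy)phenyl]-6,7,8-trimethoxy-3,4-dihydro-2H-chromene | COCOc1c([C@H]2COc3c(cc(OC)c(OC)c3OC)C2)ccc(OC)c1OC
A7 | alternative 3 | [3,4-dimethoxy-2-(methoxymethoxy)phenyl]lithium | [Li]c1ccc(OC)c(OC)c1OCOC
A8 | alternative 3 | 2-ethenyl-4,4,5,5-tetramethyl-1,3,2-dioxaborolane (vinylboronic acid pinacol ester) | C=CB1OC(C)(C)C(C)(C)O1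
A9 | alternative 3 | 1-(benzyloxy)-6-bromo-2,3,4-trimethoxybenzene | COc1cc(Br)c(OCc2ccccc2)c(OC)c1OC
A10 | alternative 3 | 2-[(1S)-2-[2-(benzyloxy)-3,4,5-trimethoxyphenyl]-1-[3,4-dimethoxy-2-(methoxymethoxy)phenyl]ethyl]-4,4,5,5-tetramethyl-1,3,2-dioxaborolane | COCOc1c([C@H](Cc2cc(OC)c(OC)c(OC)c2OCc2ccccc2)B2OC(C)(C)C(C)(C)O2)ccc(OC)c1OC
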